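**Retrosynthetic overview**

1. Endgame: hydrogenolysis of two aryl benzyl ethers and acid removal of an acetonide and a silyl ether. Before that, the C3–CH2Ar bond of the lactone (numbered O1, C2 carbonyl, C3, C4, C5) is made by anti-selective alkylation of the C4-substituted lactone enolate with a benzylic bromide that carries the erythro arylglycerol β-aryl ether.
2. Enabling feature: without the C3 benzyl group, C4 of the lactone has two CH2 ring neighbours (C3 and C5). Removing O1 joins C5 to the carbonyl carbon C2 and leaves a locally symmetric 3-(arylmethyl)cyclobutanone with two diastereotopic CH2–C(=O) bonds. A catalytic asymmetric Baeyer–Villiger ring expansion therefore makes the O1–C5 bond, closes the γ-lactone and sets C4 in one operation.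
3. Cyclobutanone: the intact four-membered ring comes from 3-(bromomethyl)cyclobutanone by Negishi coupling with a 5-bromo-2,3-dihydrobenzofuran. That ring system comes from an Evans aldol (sets C3) and an acid-mediated, trans-selective C2–O closure.
4. Arylglycerol ether: Mitsunobu inversion of methyl D-glycerate by a vanillyl phenol (C8–O), Weinreb ketone synthesis, chelation-controlled reduction (C7), acetonide, benzylic bromide.
5. Order of ring formation: the 1,3-dioxane (protecting ring) and, independently, the dihydrofuran ring of the benzofuran; then the cyclobutanone is attached; the γ-lactone ring is formed last, by ring expansion.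

Key step: step 20

Assumption: the S-configured phosphoric acid of step 20 is taken to be the catalyst enantiomer that makes the 4R lactone from a 3-(arylmethyl)cyclobutanone; if the sense of induction is the opposite one, the R acid is used and nothing else changes.

Abbreviations: TBS = tert-butyldimethylsilyl, Bn = benzyl, MOM = methoxymethyl.

**Route**

Step 1
Reactants: 1 vanillyl alcohol
Product: 2 4-(TBSO-methyl)-2-methoxyphenol
Conditions: TBSCl (1.0 equiv), imidazole, DMF/CH2Cl2, 0 °C
Reagents that add atoms: tert-butyldimethylsilyl chloride, CC(C)(C)[Si](C)(C)Cl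
Why: Selective O-silylation: with one equivalent at 0 °C the primary benzylic hydroxyl should react ahead of the hydrogen-bonded, ortho-substituted phenol.

Step 2
Reactants: 3 methyl (R)-2,3-dihydroxypropanoate
Product: 4 methyl (R)-3-(TBSO)-2-hydroxypropanoate
Conditions: TBSCl (1.05 equiv), imidazole, CH2Cl2, 0 °C
Reagents that add atoms: tert-butyldimethylsilyl chloride, CC(C)(C)[Si](C)(C)Cl
Why: Selective O-silylation of the primary hydroxyl over the secondary α-hydroxyl; the stereocentre is not touched.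

Step 3
Reactants: 2 4-(TBSO-methyl)-2-methoxyphenol; 4 methyl (R)-3-(TBSO)-2-hydroxypropanoate
Product: 5 methyl (S)-3-(TBSO)-2-[4-(TBSO-methyl)-2-methoxyphenoxy]propanoate
Conditions: PPh3, DIAD, THF, 0 °C to rt
Reagents that add atoms: none
Why: Mitsunobu etherification of an α-hydroxy ester with a phenol is an SN2 displacement of the oxyphosphonium group, so the R centre of 4 should be inverted cleanly to the S aryl ether (the future C8).

Step 4
Reactants: 5 methyl (S)-3-(TBSO)-2-[4-(TBSO-methyl)-2-methoxyphenoxy]propanoate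
Product: 6 (S)-3-(TBSO)-2-[4-(TBSO-methyl)-2-methoxyphenoxy]-N-methoxy-N-methylpropanamide
Conditions: MeNH(OMe)·HCl, iPrMgCl, THF, −20 °C; aq. NH4Cl
Reagents that add atoms: N,O-dimethylhydroxylamine hydrochloride, CNOC.Cl
Why: Direct ester aminolysis by the magnesium amide (Weinreb amide formation) at low temperature, conditions under which α-alkoxy esters normally keep their configuration.

Step 5
Reactants: 6 the Weinreb amide; 7 1-(benzyloxy)-4-bromo-2-methoxybenzene
Product: 9 (S)-1-(4-benzyloxy-3-methoxyphenyl)-3-(TBSO)-2-[4-(TBSO-methyl)-2-methoxyphenoxy]propan-1-one, via aryllithium 8 (not isolated)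
Conditions: 7, n-BuLi, THF, −78 °C; then 6, −78 °C; aq. NH4Cl
Reagents that add atoms: none
Why: Bromine–lithium exchange gives the aryllithium, which should add only once because the chelated tetrahedral adduct survives until work-up (Weinreb ketone synthesis); at −78 °C the α-stereocentre should not be deprotonated.

Step 6
Reactants: 9 the α-aryloxy ketone
Product: 10 (1R,2S)-1-(4-benzyloxy-3-methoxyphenyl)-3-(TBSO)-2-[4-(TBSO-methyl)-2-methoxyphenoxy]propan-1-ol (erythro)
Conditions: Zn(BH4)2, Et2O, −40 to 0 °C; aq. NH4Cl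
Reagents that add atoms: none
Why: Chelation-controlled reduction (Cram cyclic model): zinc should bridge the carbonyl oxygen and the α-aryloxy oxygen (helped by its ortho-methoxy group), hydride enters from the face of the small α-hydrogen, and the carbinol centre is set R, anti to the aryloxy group, which is the erythro isomer.

Step 7
Reactants: 10 the erythro alcohol
Product: 11 (1R,2S)-1-(4-benzyloxy-3-methoxyphenyl)-2-[4-(hydroxymethyl)-2-methoxyphenoxy]propane-1,3-diol
Conditions: Bu4NF, THF, 0 °C to rt; aq. NH4Cl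
Reagents that add atoms: none
Why: Fluoride-mediated desilylation should cleave both primary silyl ethers and leave the benzyl ether and both stereocentres alone.

Step 8
Reactants: 11 the triol
Product: 12 [4-{[(4R,5S)-4-(4-benzyloxy-3-methoxyphenyl)-2,2-dimethyl-1,3-dioxan-5-yl]oxy}-3-methoxyphenyl]methanol
Conditions: 2,2-dimethoxypropane, PPTS (cat.), acetone, rt; aqueous work-up
Reagents that add atoms: 2,2-dimethoxypropane, COC(C)(C)OC
Why: Acid-catalysed transketalization should close the six-membered isopropylidene acetal on the only 1,3-diol pair, and any mixed ketal on the lone benzylic alcohol falls off on work-up.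

Step 9
Reactants: 12 the acetonide alcohol
Product: 13 (4R,5S)-4-(4-benzyloxy-3-methoxyphenyl)-5-[4-(bromomethyl)-2-methoxyphenoxy]-2,2-dimethyl-1,3-dioxane
Conditions: CBr4, PPh3, 2,6-lutidine, CH2Cl2, 0 °C; used at once
Reagents that add atoms: carbon tetrabromide, BrC(Br)(Br)Br
Why: Appel bromination converts the electron-rich primary benzylic alcohol under neutral conditions that the acetonide should tolerate.

Step 10
Reactants: 14 4-bromo-2-methoxyphenol
Product: 15 1-(allyloxy)-4-bromo-2-methoxybenzene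
Conditions: allyl bromide, K2CO3, acetone, reflux
Reagents that add atoms: allyl bromide, C=CCBr
Why: Williamson O-allylation of the phenoxide.

Step 11
Reactants: 15 the allyl aryl ether
Product: 17 2-allyl-4-bromo-6-methoxyphenol, via dienone 16 (not isolated)
Conditions: N,N-diethylaniline, 190 °C
Reagents that add atoms: none
Why: Aromatic Claisen rearrangement, a [3,3]-sigmatropic shift to the only free ortho position, followed by tautomerization of the dienone to the phenol.

Step 12
Reactants: 17 2-allyl-4-bromo-6-methoxyphenol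
Product: 18 1-allyl-5-bromo-3-methoxy-2-(methoxymethoxy)benzene
Conditions: MOMCl, iPr2NEt, CH2Cl2, 0 °C to rt
Reagents that add atoms: chloromethyl methyl ether, COCCl
Why: O-alkylation of the phenol gives an acetal protecting group that should survive ozone, chlorite, the boron enolate and LiBH4 and comes off with acid in step 17.

Step 13
Reactants: 18 the MOM ether
Product: 20 2-[5-bromo-3-methoxy-2-(methoxymethoxy)phenyl]acetic acid, via arylacetaldehyde 19 (not isolated)
Conditions: O3, CH2Cl2/MeOH, −78 °C; Me2S; then NaClO2, NaH2PO4, 2-methyl-2-butene, t-BuOH/H2O, 0 °C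
Reagents that add atoms: ozone, [O-][O+]=O; sodium chlorite, [Na+].[O-]Cl=O
Why: Ozonolysis of the terminal alkene with reductive work-up gives the arylacetaldehyde, which is oxidized without isolation by the Pinnick protocol; the alkene should react with ozone far faster than the brominated ring.

Step 14
Reactants: 20 the arylacetic acid; 21 (S)-4-benzyloxazolidin-2-one
Product: 23 (S)-4-benzyl-3-{2-[5-bromo-3-methoxy-2-(methoxymethoxy)phenyl]acetyl}oxazolidin-2-one, via pivalic mixed anhydride 22 (not isolated)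
Conditions: PivCl, Et3N, THF, −20 °C; then 21, LiCl, rt
Reagents that add atoms: none
Why: N-acylation of the oxazolidinone through the mixed anhydride, which should be attacked at the less hindered arylacetyl carbonyl.

Step 15
Reactants: 23 the N-arylacetyl oxazolidinone; 24 4-(benzyloxy)-3-methoxybenzaldehyde
Product: 26 (S)-4-benzyl-3-{(2S,3S)-3-(4-benzyloxy-3-methoxyphenyl)-2-[5-bromo-3-methoxy-2-(methoxymethoxy)phenyl]-3-hydroxypropanoyl}oxazolidin-2-one, via Z-boron enolate 25 (not isolated)
Conditions: Bu2BOTf, iPr2NEt, CH2Cl2, −78 to 0 °C; then 24, −78 to 0 °C; pH 7 buffer, MeOH, H2O2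
Reagents that add atoms: none
Why: Evans syn-aldol addition: the Z-boron enolate reacts through a Zimmerman–Traxler chair on the face opposite the benzyl group of the auxiliary, which sets the α-centre S (it becomes C3 R of the dihydrobenzofuran); the carbinol centre is also set S but is re-formed in step 17.

Step 16
Reactants: 26 the aldol adduct
Product: 27 (1S,2R)-1-(4-benzyloxy-3-methoxyphenyl)-2-[5-bromo-3-methoxy-2-(methoxymethoxy)phenyl]propane-1,3-diol
Conditions: LiBH4, THF/MeOH, 0 °C; aq. NH4Cl
Reagents that add atoms: none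
Why: Reductive cleavage of the N-acyloxazolidinone with LiBH4 gives the primary alcohol and returns the auxiliary; the aryl bromide, benzyl ether and acetal should be inert.

Step 17
Reactants: 27 the MOM-protected diol
Product: 29 [(2S,3R)-2-(4-benzyloxy-3-methoxyphenyl)-5-bromo-7-methoxy-2,3-dihydro-1-benzofuran-3-yl]methanol, via free phenol 28 (not isolated)
Conditions: HCl, MeOH, 45 °C
Reagents that add atoms: none
Why: Acid removes the MOM acetal and then ionizes the 4-alkoxybenzylic alcohol to a quinone-methide-like cation that the freed phenol captures to close the five-membered ring; the closure is reversible under these conditions and should settle on the trans isomer, so C2 is set S by the C3 centre (thermodynamic control).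

Step 18
Reactants: 29 the dihydrobenzofuran alcohol
Product: 30 (2S,3R)-2-(4-benzyloxy-3-methoxyphenyl)-5-bromo-3-(TBSO-methyl)-7-methoxy-2,3-dihydro-1-benzofuran
Conditions: TBSCl, imidazole, DMF, rt
Reagents that add atoms: tert-butyldimethylsilyl chloride, CC(C)(C)[Si](C)(C)Cl
Why: O-silylation of the primary alcohol protects it against the base of step 21.

Step 19
Reactants: 30 the aryl bromide; 31 3-(bromomethyl)cyclobutan-1-one
Product: 33 3-{[(2S,3R)-2-(4-benzyloxy-3-methoxyphenyl)-3-(TBSO-methyl)-7-methoxy-2,3-dihydro-1-benzofuran-5-yl]methyl}cyclobutan-1-one, via organozinc 32 (not isolated)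
Conditions: 31, Zn dust, LiCl, THF, 40 °C; then 30, Pd(OAc)2 (2 mol %), SPhos (4 mol %), THF, 50 °C
Reagents that add atoms: none
Why: Negishi sp3–sp2 cross-coupling: zinc inserts into the primary C–Br bond (alkylzinc halides tolerate ketones) and the biarylphosphine–palladium catalyst should couple the primary alkylzinc with the electron-rich aryl bromide faster than β-hydride elimination.

Step 20
Reactants: 33 the cyclobutanone
Product: 35 (4R)-4-{[(2S,3R)-2-(4-benzyloxy-3-methoxyphenyl)-3-(TBSO-methyl)-7-methoxy-2,3-dihydro-1-benzofuran-5-yl]methyl}oxolan-2-one, via Criegee adduct 34 (not isolated)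
Conditions: (S)-3,3'-di(pyren-1-yl)-H8-BINOL hydrogen phosphate (10 mol %), 30% aq. H2O2 (1.5 equiv), CHCl3, −40 °C
Reagents that add atoms: hydrogen peroxide, OO
Why: Baeyer–Villiger oxidation run as a catalytic local desymmetrization: the chiral phosphoric acid activates the strained ketone and H2O2, the hydroperoxide adds to give the Criegee adduct, and one α-CH2 shifts from the carbonyl carbon to the proximal peroxide oxygen with loss of water, so that a C–C bond of the four-membered ring is cleaved as the O1–C5 bond is made. The closest known reaction type is the phosphoric-acid- or metal-catalysed asymmetric Baeyer–Villiger oxidation of 3-aryl- and 3-benzylcyclobutanones with H2O2 or peracids. The five-membered lactone closes by ring expansion, a 1,2-shift of carbon to oxygen with retention at the migrating carbon, and not by cyclization of an open chain, so no Baldwin-type constraint applies. The new stereocentre C4 is set by the catalyst alone: the chiral phosphate holds the Criegee adduct in a hydrogen-bonded array in which only one of the two diastereotopic CH2 groups can lie antiperiplanar to the O–O bond, and the remote centres of the dihydrobenzofuran should have no say. Regioselectivity is not an issue because both candidates for migration are CH2 groups and give the same constitution; what the step needs is group selectivity between them, and because 33 is already enantiopure the minor outcome is a diastereomer that can be removed by chromatography. Chemoselectivity rests on ring strain: the cyclobutanone should react with aqueous H2O2 at −40 °C while the electron-rich arenes, the benzyl ether and the silyl ether are not touched.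

Step 21
Reactants: 35 the β-substituted lactone; 13 the benzylic bromide
Product: 37 (3R,4R)-3-[4-{[(4R,5S)-4-(4-benzyloxy-3-methoxyphenyl)-2,2-dimethyl-1,3-dioxan-5-yl]oxy}-3-methoxybenzyl]-4-{[(2S,3R)-2-(4-benzyloxy-3-methoxyphenyl)-3-(TBSO-methyl)-7-methoxy-2,3-dihydro-1-benzofuran-5-yl]methyl}oxolan-2-one, via lithium enolate 36 (not isolated)
Conditions: LiN(SiMe3)2, THF, −78 °C; then 13, DMPU, −78 to −40 °C
Reagents that add atoms: none
Why: Enolate alkylation of a β-substituted γ-butyrolactone with a benzylic bromide should occur on the ring face anti to the C4 substituent (1,2-induction), which sets C3 R, trans to C4, the usual outcome for dibenzylbutyrolactones.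

Step 22
Reactants: 37 the fully protected compound
Product: 38 (3R,4R)-3-[4-{[(1R,2S)-1-(4-benzyloxy-3-methoxyphenyl)-1,3-dihydroxypropan-2-yl]oxy}-3-methoxybenzyl]-4-{[(2S,3R)-2-(4-benzyloxy-3-methoxyphenyl)-3-(hydroxymethyl)-7-methoxy-2,3-dihydro-1-benzofuran-5-yl]methyl}oxolan-2-one
Conditions: AcOH/THF/H2O (3:1:1), 40 °C
Reagents that add atoms: none
Why: Mild aqueous acid should hydrolyse the isopropylidene acetal and the primary silyl ether in one operation while being too weak to ionize the benzylic alcohol or open the lactone.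

Step 23
Reactants: 38 the bis(benzyl ether)
Product: 39 CNP0298853.1
Conditions: H2 (1 atm), 10% Pd/C, EtOAc/EtOH, rt, stopped at full conversion
Reagents that add atoms: none
Why: Hydrogenolysis of the two aryl benzyl ethers under neutral conditions should be much faster than cleavage of the benzylic C–O bonds of the dihydrobenzofuran and of the secondary alcohol.

**Compound list**

1 | vanillyl alcohol | COc1cc(CO)ccc1O | starting material
2 | 4-(TBSO-methyl)-2-methoxyphenol | COc1cc(CO[Si](C)(C)C(C)(C)C)ccc1O | intermediate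
3 | methyl (R)-2,3-dihydroxypropanoate | COC(=O)[C@H](O)CO | starting material
4 | methyl (R)-3-(TBSO)-2-hydroxypropanoate | COC(=O)[C@H](O)CO[Si](C)(C)C(C)(C)C | intermediate
5 | methyl (S)-3-(TBSO)-2-[4-(TBSO-methyl)-2-methoxyphenoxy]propanoate | COC(=O)[C@@H](Oc1ccc(CO[Si](C)(C)C(C)(C)C)cc1OC)CO[Si](C)(C)C(C)(C)C | intermediate
6 | (S)-3-(TBSO)-2-[4-(TBSO-methyl)-2-methoxyphenoxy]-N-methoxy-N-methylpropanamide | CON(C)C(=O)[C@@H](Oc1ccc(CO[Si](C)(C)C(C)(C)C)cc1OC)CO[Si](C)(C)C(C)(C)C | intermediate
7 | 1-(benzyloxy)-4-bromo-2-methoxybenzene | COc1cc(Br)ccc1OCc1ccccc1 | starting material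
8 | (4-benzyloxy-3-methoxyphenyl)lithium (not isolated) | COc1cc([Li])ccc1OCc1ccccc1 | intermediate
9 | (S)-1-(4-benzyloxy-3-methoxyphenyl)-3-(TBSO)-2-[4-(TBSO-methyl)-2-methoxyphenoxy]propan-1-one | COc1cc(C(=O)[C@@H](Oc2ccc(CO[Si](C)(C)C(C)(C)C)cc2OC)CO[Si](C)(C)C(C)(C)C)ccc1OCc1ccccc1 | intermediate
10 | (1R,2S)-1-(4-benzyloxy-3-methoxyphenyl)-3-(TBSO)-2-[4-(TBSO-methyl)-2-methoxyphenoxy]propan-1-ol | COc1cc([C@@H](O)[C@H](CO[Si](C)(C)C(C)(C)C)Oc2ccc(CO[Si](C)(C)C(C)(C)C)cc2OC)ccc1OCc1ccccc1 | intermediate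
11 | (1R,2S)-1-(4-benzyloxy-3-methoxyphenyl)-2-[4-(hydroxymethyl)-2-methoxyphenoxy]propane-1,3-diol | COc1cc([C@@H](O)[C@H](CO)Oc2ccc(CO)cc2OC)ccc1OCc1ccccc1 | intermediate
12 | [4-{[(4R,5S)-4-(4-benzyloxy-3-methoxyphenyl)-2,2-dimethyl-1,3-dioxan-5-yl]oxy}-3-methoxyphenyl]methanol | COc1cc([C@H]2OC(C)(C)OC[C@@H]2Oc2ccc(CO)cc2OC)ccc1OCc1ccccc1 | intermediate
13 | (4R,5S)-4-(4-benzyloxy-3-methoxyphenyl)-5-[4-(bromomethyl)-2-methoxyphenoxy]-2,2-dimethyl-1,3-dioxane | COc1cc([C@H]2OC(C)(C)OC[C@@H]2Oc2ccc(CBr)cc2OC)ccc1OCc1ccccc1 | intermediate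
14 | 4-bromo-2-methoxyphenol | COc1cc(Br)ccc1O | starting material
15 | 1-(allyloxy)-4-bromo-2-methoxybenzene | C=CCOc1ccc(Br)cc1OC | intermediate
16 | 6-allyl-4-bromo-2-methoxycyclohexa-2,4-dien-1-one (not isolated) | C=CCC1C=C(Br)C=C(OC)C1=O | intermediate
17 | 2-allyl-4-bromo-6-methoxyphenol | C=CCc1cc(Br)cc(OC)c1O | intermediate
18 | 1-allyl-5-bromo-3-methoxy-2-(methoxymethoxy)benzene | C=CCc1cc(Br)cc(OC)c1OCOC | intermediate
19 | 2-[5-bromo-3-methoxy-2-(methoxymethoxy)phenyl]acetaldehyde (not isolated) | O=CCc1cc(Br)cc(OC)c1OCOC | intermediate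
20 | 2-[5-bromo-3-methoxy-2-(methoxymethoxy)phenyl]acetic acid | OC(=O)Cc1cc(Br)cc(OC)c1OCOC | intermediate
21 | (S)-4-benzyloxazolidin-2-one | O=C1OC[C@H](Cc2ccccc2)N1 | starting material
22 | mixed anhydride of 20 and pivalic acid (not isolated) | CC(C)(C)C(=O)OC(=O)Cc1cc(Br)cc(OC)c1OCOC | intermediate
23 | (S)-4-benzyl-3-{2-[5-bromo-3-methoxy-2-(methoxymethoxy)phenyl]acetyl}oxazolidin-2-one | O=C(Cc1cc(Br)cc(OC)c1OCOC)N1[C@@H](Cc2ccccc2)COC1=O | intermediate
24 | 4-(benzyloxy)-3-methoxybenzaldehyde | COc1cc(C=O)ccc1OCc1ccccc1 | starting material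
25 | Z-dibutylboron enolate of 23 (not isolated) | CCCCB(CCCC)O/C(=C\c1cc(Br)cc(OC)c1OCOC)N1[C@@H](Cc2ccccc2)COC1=O | intermediate
26 | (S)-4-benzyl-3-{(2S,3S)-3-(4-benzyloxy-3-methoxyphenyl)-2-[5-bromo-3-methoxy-2-(methoxymethoxy)phenyl]-3-hydroxypropanoyl}oxazolidin-2-one | O=C(N1[C@@H](Cc2ccccc2)COC1=O)[C@@H](c1cc(Br)cc(OC)c1OCOC)[C@H](O)c1ccc(OCc2ccccc2)c(OC)c1 | intermediate
27 | (1S,2R)-1-(4-benzyloxy-3-methoxyphenyl)-2-[5-bromo-3-methoxy-2-(methoxymethoxy)phenyl]propane-1,3-diol | OC[C@@H](c1cc(Br)cc(OC)c1OCOC)[C@H](O)c1ccc(OCc2ccccc2)c(OC)c1 | intermediate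
28 | (1S,2R)-1-(4-benzyloxy-3-methoxyphenyl)-2-(5-bromo-2-hydroxy-3-methoxyphenyl)propane-1,3-diol (not isolated) | OC[C@@H](c1cc(Br)cc(OC)c1O)[C@H](O)c1ccc(OCc2ccccc2)c(OC)c1 | intermediate
29 | [(2S,3R)-2-(4-benzyloxy-3-methoxyphenyl)-5-bromo-7-methoxy-2,3-dihydro-1-benzofuran-3-yl]methanol | COc1cc(Br)cc2[C@H](CO)[C@@H](c3ccc(OCc4ccccc4)c(OC)c3)Oc12 | intermediate
30 | (2S,3R)-2-(4-benzyloxy-3-methoxyphenyl)-5-bromo-3-(TBSO-methyl)-7-methoxy-2,3-dihydro-1-benzofuran | COc1cc(Br)cc2[C@H](CO[Si](C)(C)C(C)(C)C)[C@@H](c3ccc(OCc4ccccc4)c(OC)c3)Oc12 | intermediate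
31 | 3-(bromomethyl)cyclobutan-1-one | O=C1CC(CBr)C1 | starting material
32 | [(3-oxocyclobutyl)methyl]zinc bromide (not isolated) | O=C1CC(C[Zn]Br)C1 | intermediate
33 | 3-{[(2S,3R)-2-(4-benzyloxy-3-methoxyphenyl)-3-(TBSO-methyl)-7-methoxy-2,3-dihydro-1-benzofuran-5-yl]methyl}cyclobutan-1-one | COc1cc(CC3CC(=O)C3)cc2[C@H](CO[Si](C)(C)C(C)(C)C)[C@@H](c3ccc(OCc4ccccc4)c(OC)c3)Oc12 | intermediate
34 | 1-hydroperoxy-3-(arylmethyl)cyclobutan-1-ol, the Criegee adduct of 33 (not isolated) | COc1cc(CC3CC(O)(OO)C3)cc2[C@H](CO[Si](C)(C)C(C)(C)C)[C@@H](c3ccc(OCc4ccccc4)c(OC)c3)Oc12 | intermediate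
35 | (4R)-4-{[(2S,3R)-2-(4-benzyloxy-3-methoxyphenyl)-3-(TBSO-methyl)-7-methoxy-2,3-dihydro-1-benzofuran-5-yl]methyl}oxolan-2-one | COc1cc(C[C@H]3COC(=O)C3)cc2[C@H](CO[Si](C)(C)C(C)(C)C)[C@@H](c3ccc(OCc4ccccc4)c(OC)c3)Oc12 | intermediate
36 | lithium enolate of 35 (not isolated) | COc1cc(C[C@H]3COC(O[Li])=C3)cc2[C@H](CO[Si](C)(C)C(C)(C)C)[C@@H](c3ccc(OCc4ccccc4)c(OC)c3)Oc12 | intermediate
37 | (3R,4R)-3-[4-{[(4R,5S)-4-(4-benzyloxy-3-methoxyphenyl)-2,2-dimethyl-1,3-dioxan-5-yl]oxy}-3-methoxybenzyl]-4-{[(2S,3R)-2-(4-benzyloxy-3-methoxyphenyl)-3-(TBSO-methyl)-7-methoxy-2,3-dihydro-1-benzofuran-5-yl]methyl}oxolan-2-one | COc1cc([C@H]2OC(C)(C)OC[C@@H]2Oc2ccc(C[C@H]3C(=O)OC[C@@H]3Cc3cc(OC)c4c(c3)[C@H](CO[Si](C)(C)C(C)(C)C)[C@@H](c3ccc(OCc5ccccc5)c(OC)c3)O4)cc2OC)ccc1OCc1ccccc1 | intermediate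
38 | bis(benzyl ether) of the target at both phenols | COc1cc([C@@H](O)[C@H](CO)Oc2ccc(C[C@H]3C(=O)OC[C@@H]3Cc3cc(OC)c4c(c3)[C@H](CO)[C@@H](c3ccc(OCc5ccccc5)c(OC)c3)O4)cc2OC)ccc1OCc1ccccc1 | intermediate
39 | CNP0298853.1, (3R,4R)-3-[4-{[(1R,2S)-1,3-dihydroxy-1-(4-hydroxy-3-methoxyphenyl)propan-2-yl]oxy}-3-methoxybenzyl]-4-{[(2S,3R)-2-(4-hydroxy-3-methoxyphenyl)-3-(hydroxymethyl)-7-methoxy-2,3-dihydro-1-benzofuran-5-yl]methyl}oxolan-2-one | COc1cc([C@@H](O)[C@H](CO)Oc2ccc(C[C@H]3C(=O)OC[C@@H]3Cc3cc(OC)c4c(c3)[C@H](CO)[C@@H](c3ccc(O)c(OC)c3)O4)cc2OC)ccc1O | target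

**Step count and risks**

Total step count: 23. Longest linear sequence: 14 steps (steps 10 to 23, from 4-bromo-2-methoxyphenol 14). The arylglycerol branch (steps 1 to 9) joins at step 21.

Steps most likely to fail:

1. Step 20 (key step). What may go wrong: weak discrimination between the two diastereotopic methylene groups during the migration, so that much of the material ends up as the 4S epimer and the separation of diastereomers becomes wasteful. Fallback, setting out from 30 and coming back at 35: bromine–lithium exchange on 30 (n-BuLi, THF, −78 °C) and quench with DMF would give the 5-carbaldehyde F1. Stobbe condensation with dimethyl succinate (KOt-Bu, t-BuOH) would give the E-arylidenesuccinic acid monomethyl ester F2. Hydrogenation with [Rh(cod)2]BF4 and Me-DuPhos (the ligand enantiomer that gives the R centre) would give the R monoester F3. Reduction of the ester in the presence of the carboxylate with Ca(BH4)2 (from CaCl2 and NaBH4, EtOH) and mild acidification would close lactone 35, here through the acyl–oxygen bond.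

2. Step 6. What may go wrong: incomplete chelation, so that open-chain (Felkin–Anh) delivery of hydride competes and facial selectivity at the ketone is poor. Fallback, setting out from 9 and coming back at 10: reduction with LiBH(s-Bu)3 in THF at −78 °C would follow the Felkin–Anh path and give the threo (1S,2S) alcohol F4. Mitsunobu reaction with 4-nitrobenzoic acid (PPh3, DIAD) would invert the benzylic centre and give the erythro (1R,2S) 4-nitrobenzoate F5. Methanolysis with K2CO3 in MeOH would then give 10.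

3. Step 19. What may go wrong: slow zinc insertion, self-addition or protonation of the keto-organozinc reagent, and sluggish oxidative addition to the electron-rich aryl bromide, leading to reduction in place of coupling. Fallback, setting out from 30 and coming back at 33: Stille coupling with allyltributylstannane (Pd(PPh3)4, toluene, 100 °C) would give the 5-allyl compound F6. A [2+2] cycloaddition with dichloroketene (Cl3CCOCl, Zn–Cu couple, Et2O) would give the 2,2-dichlorocyclobutanone F7 as a mixture at the new ring carbon, which does not matter. Dechlorination with Zn in AcOH would give 33.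

**Further compounds**

F1 | step 20 | (2S,3R)-2-(4-benzyloxy-3-methoxyphenyl)-3-(TBSO-methyl)-7-methoxy-2,3-dihydro-1-benzofuran-5-carbaldehyde | COc1cc(C=O)cc2[C@H](CO[Si](C)(C)C(C)(C)C)[C@@H](c3ccc(OCc4ccccc4)c(OC)c3)Oc12
F2 | step 20 | (E)-3-(methoxycarbonyl)-4-[(2S,3R)-2-(4-benzyloxy-3-methoxyphenyl)-3-(TBSO-methyl)-7-methoxy-2,3-dihydro-1-benzofuran-5-yl]but-3-enoic acid | COc1cc(/C=C(\CC(=O)O)C(=O)OC)cc2[C@H](CO[Si](C)(C)C(C)(C)C)[C@@H](c3ccc(OCc4ccccc4)c(OC)c3)Oc12
F3 | step 20 | (R)-3-(methoxycarbonyl)-4-[(2S,3R)-2-(4-benzyloxy-3-methoxyphenyl)-3-(TBSO-methyl)-7-methoxy-2,3-dihydro-1-benzofuran-5-yl]butanoic acid | COc1cc(C[C@H](CC(=O)O)C(=O)OC)cc2[C@H](CO[Si](C)(C)C(C)(C)C)[C@@H](c3ccc(OCc4ccccc4)c(OC)c3)Oc12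
F4 | step 6 | (1S,2S)-1-(4-benzyloxy-3-methoxyphenyl)-3-(TBSO)-2-[4-(TBSO-methyl)-2-methoxyphenoxy]propan-1-ol | COc1cc([C@H](O)[C@H](CO[Si](C)(C)C(C)(C)C)Oc2ccc(CO[Si](C)(C)C(C)(C)C)cc2OC)ccc1OCc1ccccc1
F5 | step 6 | (1R,2S)-1-(4-benzyloxy-3-methoxyphenyl)-3-(TBSO)-2-[4-(TBSO-methyl)-2-methoxyphenoxy]propyl 4-nitrobenzoate | COc1cc([C@@H](OC(=O)c2ccc(cc2)[N+](=O)[O-])[C@H](CO[Si](C)(C)C(C)(C)C)Oc2ccc(CO[Si](C)(C)C(C)(C)C)cc2OC)ccc1OCc1ccccc1
F6 | step 19 | (2S,3R)-5-allyl-2-(4-benzyloxy-3-methoxyphenyl)-3-(TBSO-methyl)-7-methoxy-2,3-dihydro-1-benzofuran | COc1cc(CC=C)cc2[C@H](CO[Si](C)(C)C(C)(C)C)[C@@H](c3ccc(OCc4ccccc4)c(OC)c3)Oc12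
F7 | step 19 | 2,2-dichloro-3-{[(2S,3R)-2-(4-benzyloxy-3-methoxyphenyl)-3-(TBSO-methyl)-7-methoxy-2,3-dihydro-1-benzofuran-5-yl]methyl}cyclobutan-1-one | COc1cc(CC3CC(=O)C3(Cl)Cl)cc2[C@H](CO[Si](C)(C)C(C)(C)C)[C@@H](c3ccc(OCc4ccccc4)c(OC)c3)Oc12
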